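If the reading at 6.00 h is set out as a ledger of the D charged, two runs already give a rule for the next charge at that time and that L. D is the limiting reagent, with L held at 0.58 mM.

the same everywhere: L 0.58 mM (held)

| flask | D | remark | time |
|---|---|---|---|
| summer | 14 mM | run made earlier |  |
| autumn | 65 mM | run made earlier |  |
| eta | 12 mM |  | 6.0 h |
| delta | 25 mM |  | 6.0 h |
| gamma | 50 mM |  | 6.0 h |

| run | time / h | Z / % |
|---|---|---|
| summer | 0.500 | 0.1 |
| summer | 1.00 | 0.2 |
| summer | 2.50 | 1.0 |
| summer | 6.00 | 6.2 |
| autumn | 0.500 | 0.4 |
| autumn | 1.00 | 0 |
| autumn | 2.50 | 1.5 |
| autumn | 6.00 | 3.8 |

(readings scatter by 0.3 percentage points)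

- the numbers in the tables scatter with a standard deviation of 0.3 percentage points
- at the start none of L is in solution
- a reading or a percentage of Z counts all its forms, free or not
- the concentration of Z that is asked is that of its free form alone
- "hardly changes" means that all values lie within two and a half points (for a concentration: within two and a half percent of the largest)

1. [Z] (only what is free in solution) at the end for eta, delta, gamma, in this order
2. the course of these numbers from the first flask to the last (falls all the way / falls, then rises / rises all the way / hardly changes / rises, then falls)

The ledger opens with summer at 6.00 h: 6.2% of the charge is read as Z, and 93.8% stays unread. In autumn the entries are 3.8% and 96.2%. The readings cannot say what the unread entry holds.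

I work in powers of ten. From summer to autumn the charge grows by 0.667 decades, and the Z entry falls by 0.213 decades. Their ratio, the decades of Z fraction lost per decade of charge at 6.00 h, is my yield slope, s = 0.319. As a reading it carries an uncertainty of about 0.0603.

Starting from summer, s enters Z at 6.51% for eta, 5.15% for delta and 4.13% for gamma. The slope is below one, so my entries for counted Z rise with the charge: 0.781 mM, 1.29 mM, 2.07 mM. These are estimates, and free Z is a part of counted Z that the readings do not split off. Assuming a steady free share, I commit to free Z below them, rising all the way.

The forecast gives 0.55 mM, 2.7 mM and 2.4 mM, with the course rises, then falls, on the ground that at gamma "suppression dominates". Its delta stands above my estimate of counted Z, and its gamma stands below its delta, where mine rises.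

    D → G (k = 0.00148 min⁻¹)
    J + G → Z (k = 1.88 L mol⁻¹ min⁻¹)
    J + Z ⇌ E, settled at all times (K = 5100 L mol⁻¹)
    L ⇌ J, rate k4*(csat - [J]) (kL = 0.0338 min⁻¹)

The flasks give 0.237 mM, 0.489 mM and 0.929 mM of free Z, and the course rises all the way. In eta at 6.00 h the books close with D 58.7%, G 35.1% and Z 6.22%, and E, at 4.25%, is counted inside that Z. That leaves 1.97% of the eta charge free. The slope s had entered 6.51% for counted Z in eta. For gamma it entered 4.13%, and gamma at 6.00 h holds 4.06% counted, with E at 2.20% of its charge.

(Readings and results come from a simulation on assumed constants; noise was put on by code.)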